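The earlier runs and the new flask were generated by integration for substances that don't exist; scatter was added.

Late in a run the excess in the product is a cumulative figure, the amount-weighted mean of what each moment made, so the last hours shift it in proportion to their share of the product. You asked for a quick number on this racemate flask; here it is as it stands.

| flask | left-handed substrate | right-handed substrate | gas | free catalyst | precatalyst | remark | time |
|---|---|---|---|---|---|---|---|
| epsilon | 0.25 M | 0.25 M | 110 mM (held) | 1.8 mol% | 0.36 mol% | the very flask that is asked about, followed so far |  |
| flask | 0.25 M | 0.25 M | 110 mM (held) | 1.8 mol% | 0.36 mol% |  | 6.0 h |

epsilon run (percent of the left-handed substrate and right-handed substrate together charged)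

| time / h | left-handed product / % | right-handed product / % |
|---|---|---|
| 0.133 | 1.4 | 0.6 |
| 0.333 | 2.8 | 1.3 |
| 0.667 | 8.5 | 3.8 |
| 1.00 | 12.4 | 5.5 |
| 1.33 | 17.6 | 7.4 |
| 2.00 | 26.5 | 10.8 |
| 2.50 | 32.0 | 14.4 |

(readings scatter by 0.5 percentage points)

- free catalyst is single-handed; left-handed substrate and right-handed substrate are mirror images of each other, charged as a racemate, each of them at the stated concentration
- at the start none of the gas is in solution
- an excess is below zero if the other one leads

- left-handed product and right-handed product together, in percent of the left-handed substrate and right-handed substrate charged together, at 6.0 h
- excess of left-handed product over right-handed product in the product at 6.0 h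
- whether the exchange between left-handed substrate and right-handed substrate keeps pace with the reaction: how far the product's excess at 6.0 h gets from its value without exchange to its value with instant exchange (above 80% keeps pace, below 20% hardly takes part, else lags behind)

Your forecast gives 93% (from 84% to 99%), an excess of 29% (from 21% to 36%) and "lags behind", on the ground that near the end “the substrate pool shrinks faster than exchange can rebalance it”.

I take your yield but part with you on the excess. At 2.50 h half of your yield is made, and its excess reads 37.9%. I see no drift beyond the scatter, so I replace the curve by its mean over all the readings:

mean excess = (left-handed sum − right-handed sum) / (both sums) = 39.6%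

Call this the mean excess: the apparent selectivity factor written as an excess, a reading with its scatter. Its error sits in the tail, so grant the last 10.0% of the product no excess at all:

excess with a dead tail = 90.0% × mean excess = 35.6%

share of the way from your no-exchange limit of 7% to the mean excess, which I take in place of the excess with instant exchange = 87.9%

So I expect an excess higher than yours, between these two figures, and an exchange that keeps pace, above 80%.

    coupling partner + free catalyst + left-handed substrate → free catalyst + left-handed product (k = 1.50 M⁻² s⁻¹)
    precatalyst → racemization catalyst (k = 2.70 × 10⁻⁴ s⁻¹)
    gas ⇌ coupling partner, rate k3*(csat - [coupling partner]) (kL = 2.90 × 10⁻⁴ s⁻¹)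
    coupling partner + free catalyst + right-handed substrate → free catalyst + right-handed product (k = 0.620 M⁻² s⁻¹)
    left-handed substrate + racemization catalyst ⇌ right-handed substrate + racemization catalyst, rate k5*[racemization catalyst]*[left-handed substrate] forward; the back reaction follows from the equilibrium constant (k = 0.520 M⁻¹ s⁻¹)

The flask gives 92.9%, an excess of 37.2% and "keeps pace", at 87% of the way. Its excess stands 2.4 percentage points under the mean excess and 8.2 points above the forecast. At 6.00 h this flask holds 3.15% left-handed and 3.94% right-handed substrate. The neighbouring flask, charged with 4.5 mol% free catalyst, reaches 99.2%. That neighbouring flask has no readings, so its excess of 35.4% can only be held against the mean excess of the 1.8 mol% run: it stands 4.2 points under it, which in the same reckoning is a dead tail of 10.6% of its product, against 6.06% in the asked flask.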